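## Retrosynthetic overview

- **Feature.** C1 (lactone CH) with its branch C15(=C17)–C16 is the stereocentre and isopropenyl group of (S)-carvone. Cleaving carvone's Cα–Cβ enone bond unrolls the six-membered ring into C13(CHO)–C14–C1–C2–C3≡C4–C18.
- **Ring C** (tetrahydrofuran O–C4–C5–C6–C7) is made last, by 5-exo opening of the (3R,4R)-epoxide at C4 by C7–OH. C19 comes just before, by methylenation of a C8 ketone.
- **Ring A** (14-membered carbocycle C1–C14) comes from hydroboration of C5=C6 and sp3–sp2 coupling of C5 with the (E)-C4 iodide. C8 stays sp3 (OTBS) until this ring is closed.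
- **Ring B** (γ-lactone O–C14–C1–C15–C16) is made first, by oxidative lactonisation of a C14/C16 diol. The C16 oxygen is installed at the carvone stage.
- **Chain.** C14–O comes from proline aminoxylation, C12/C13 from chelate-controlled crotylation, C8–C9 from acetonitrile and C5–C7 from alkoxyallylboration. Ring order: B, A, C.

Key step: step 21

Remark: cembrane numbering is used (C18 = CH3 on C4, C19 = CH2 on C8, C20 = CH3 on C12). The (8R) centre of 28–35 has no consequence, because C8 becomes sp2 in step 23. PMP = 4-methoxyphenyl, PMB = 4-methoxybenzyl, MOM = methoxymethyl, TBS = tert-butyldimethylsilyl.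

## Route

Step 1
Reactants: 1 (S)-(+)-carvone
Product: 2 (S)-10-chlorocarvone, (5S)-5-(3-chloroprop-1-en-2-yl)-2-methylcyclohex-2-en-1-one
Conditions: Ca(OCl)2, solid CO2, CH2Cl2/H2O, 0 °C
Reagents that add atoms: calcium hypochlorite, [Ca+2].[O-]Cl.[O-]Cl
Why: Ene-type allylic chlorination by HOCl made in situ should attack only the electron-rich 1,1-disubstituted alkene (the enone alkene is deactivated), placing a leaving group on the future C16 without touching the future C1.

Step 2
Reactants: 2 (S)-10-chlorocarvone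
Product: 3 (5S)-5-[3-(4-methoxyphenoxy)prop-1-en-2-yl]-2-methylcyclohex-2-en-1-one
Conditions: 4-methoxyphenol, K2CO3, KI (cat.), acetone, reflux
Reagents that add atoms: 4-methoxyphenol, COc1ccc(O)cc1
Why: Williamson ether synthesis at a primary allylic chloride (SN2 and SN2' give the same product) under mild carbonate base should spare the enone and mask C16–O as an aryl ether that later falls to the same oxidant as a PMB group.

Step 3
Reactants: 3 PMP ether of 10-hydroxycarvone
Product: 4 (1S,4S,6S)-4-[3-(4-methoxyphenoxy)prop-1-en-2-yl]-1-methyl-7-oxabicyclo[4.1.0]heptan-2-one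
Conditions: 30% H2O2, NaOH (cat.), MeOH, 0 °C
Reagents that add atoms: hydrogen peroxide, OO
Why: Weitz–Scheffer nucleophilic epoxidation touches only the enone alkene and should come in anti to the side chain; both new stereocentres are erased in step 4.

Step 4
Reactants: 4 epoxy ketone
Product: 6 (3R)-3-[3-(4-methoxyphenoxy)prop-1-en-2-yl]hept-5-ynal, via tosylhydrazone 5 (not isolated)
Conditions: TsNHNH2, CH2Cl2/AcOH (1:1), −20 °C → rt
Reagents that add atoms: p-toluenesulfonyl hydrazide, Cc1ccc(cc1)S(=O)(=O)NN (its atoms stay only in 5)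
Why: Eschenmoser–Tanabe fragmentation: hydrazone 5 opens the epoxide, loses N2 and sulfinate and breaks the Cα–Cβ bond, so the ring should unroll to the C13 aldehyde and the methyl-capped C3≡C4 alkyne with C1 unchanged.

Step 5
Reactants: 6 alkynal
Product: 9 (2R,3S)-3-[3-(4-methoxyphenoxy)prop-1-en-2-yl]hept-5-yne-1,2-diol (14R,1S), via aminoxy aldehyde 7 (not isolated), via aminoxy alcohol 8 (not isolated)
Conditions: PhNO, L-proline (20 mol %), MeCN, −20 °C; NaBH4, MeOH, 0 °C; AcOH, Zn dust, rt
Reagents that add atoms: nitrosobenzene, O=Nc1ccccc1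
Why: Proline-catalysed α-aminoxylation: the enamine of 6 is attacked at C14 by the oxygen of PhNO held by the carboxylic acid of L-proline, the sense known to give (R)-2-oxy aldehydes under catalyst control, and borohydride reduction with reductive N–O cleavage should give the diol without touching alkyne or alkene.

Step 6
Reactants: 9 diol
Product: 10 4-methoxybenzylidene acetal of 9 (C13/C14 dioxolane, both acetal epimers)
Conditions: 4-MeOC6H4CH(OMe)2, PPTS (cat.), CH2Cl2, rt
Reagents that add atoms: 4-methoxybenzaldehyde dimethyl acetal, COc1ccc(cc1)C(OC)OC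
Why: Acid-catalysed transacetalisation ties the 1,2-diol into a five-membered acetal, which removes both O–H groups before the zirconium hydride step and prepares the regioselective release of C13–OH.

Step 7
Reactants: 10 alkynyl acetal
Product: 12 (3E)-4-iodoalkene acetal (I on C4, trans to C2), via alkenylzirconocene 11 (not isolated)
Conditions: Cp2Zr(H)Cl (2 equiv), THF, rt → 45 °C, dark; I2, THF, −20 °C
Reagents that add atoms: iodine, II; Cp2Zr(H)Cl, [H][Zr](Cl)(C1C=CC=C1)C1C=CC=C1 (its atoms stay only in 11)
Why: Syn hydrozirconation then iodinolysis with retention: excess hydride and gentle warming let the regioisomeric alkenylzirconocenes equilibrate to zirconium on the less hindered methyl-bearing C4, an internal alkyne reacts ahead of a branched 1,1-disubstituted alkene, and syn H/Zr addition fixes the (E)-iodide.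

Step 8
Reactants: 12 iodoalkene acetal
Product: 13 C14 PMB ether with free C13 primary alcohol (1S,14R,3E)
Conditions: i-Bu2AlH (3 equiv), CH2Cl2, −78 → 0 °C; aq. KNaC4H4O6
Reagents that add atoms: none
Why: Reductive acetal opening: aluminium binds the less hindered primary oxygen and hydride goes to the oxocarbenium carbon, so the PMB group should end on the secondary C14 oxygen.

Step 9
Reactants: 13 primary alcohol
Product: 14 α-(PMB-oxy) aldehyde (C13 = CHO; 1S,14R,3E)
Conditions: Dess–Martin periodinane, CH2Cl2, 0 °C → rt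
Reagents that add atoms: none
Why: Dess–Martin oxidation is close to neutral, so the α-alkoxy aldehyde should form without epimerisation at C14.

Step 10
Reactants: 14 aldehyde; 15 tributyl[(E)-but-2-enyl]stannane
Product: 16 homoallylic alcohol (1S,12S,13R,14R,3E), 12,13-syn and 13,14-syn, terminal alkene C10=C11
Conditions: MgBr2·OEt2 (3 equiv), CH2Cl2, −25 °C; 15, −25 → 0 °C
Reagents that add atoms: none
Why: Lewis-acid-mediated SE2' crotylstannane addition under Cram-chelate control: magnesium bridges the aldehyde oxygen and the C14 OPMB oxygen, so attack anti to the C1 substituent should give the 13,14-syn diol pattern (13R), and the open antiperiplanar transition state gives the 12,13-syn methyl/hydroxyl pair (12S).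

Step 11
Reactants: 16 homoallylic alcohol
Product: 17 C13 MOM ether of 16
Conditions: MOMCl, i-Pr2NEt, Bu4NI (cat.), CH2Cl2, 0 °C → reflux
Reagents that add atoms: chloromethyl methyl ether, COCCl
Why: O-alkylation of the hindered secondary alcohol with the small MOM chloride gives an acetal ether that survives the later hydride, carbanion, cerium and fluoride steps.

Step 12
Reactants: 17 MOM ether
Product: 19 C10 primary alcohol, via alkyldicyclohexylborane 18 (not isolated)
Conditions: Cy2BH, THF, 0 °C → rt; NaOH, 30% H2O2, 0 °C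
Reagents that add atoms: hydrogen peroxide, OO; dicyclohexylborane, B(C1CCCCC1)C1CCCCC1 (its atoms stay only in 18)
Why: Hydroboration–oxidation: the bulky dialkylborane adds to the monosubstituted C10=C11 alkene much faster than to the branched 1,1-disubstituted C15=C17 alkene or the iodoalkene and puts boron on terminal C10.

Step 13
Reactants: 19 primary alcohol
Product: 20 C10 primary iodide
Conditions: I2, PPh3, imidazole, CH2Cl2, 0 °C
Reagents that add atoms: iodine, II
Why: Appel-type iodination converts the unhindered primary alcohol by SN2 under neutral conditions that leave all ethers and the iodoalkene alone.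

Step 14
Reactants: 20 primary iodide; 21 acetonitrile
Product: 23 C8 nitrile (C10–C9H2–C8≡N), via lithioacetonitrile 22 (not isolated)
Conditions: 21, LiN(i-Pr)2, THF, −78 °C; 20, DMPU, −78 → −20 °C
Reagents that add atoms: lithium diisopropylamide, [Li]N(C(C)C)C(C)C (its lithium stays only in 22)
Why: SN2 alkylation of lithioacetonitrile by the primary iodide adds C9 and C8, and the stabilised carbanion is too weak for iodine–lithium exchange at the sp2 C4–I bond.

Step 15
Reactants: 23 nitrile
Product: 24 C8 aldehyde
Conditions: i-Bu2AlH (1.2 equiv), CH2Cl2, −78 °C; aq. KNaC4H4O6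
Reagents that add atoms: water, O
Why: Partial reduction of a nitrile: one hydride adds, and the N-aluminium imine is hydrolysed to the aldehyde on work-up.

Step 16
Reactants: 25 allyl alcohol
Product: 26 allyl methoxymethyl ether
Conditions: MOMCl, i-Pr2NEt, CH2Cl2, 0 °C → rt
Reagents that add atoms: chloromethyl methyl ether, COCCl
Why: Simple O-alkylation of a primary alcohol supplies the C5–C7 unit in the form needed for γ-alkoxyallyl metalation.

Step 17
Reactants: 24 C8 aldehyde; 26 allyl methoxymethyl ether
Product: 28 (7R,8R)-7-OMOM-8-hydroxy alkene (7,8-syn, terminal alkene C5=C6), via alkoxyallylborane 27 (not isolated)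
Conditions: 26, s-BuLi, THF, −78 °C; (−)-Ipc2BOMe; BF3·OEt2; 24, −78 °C → rt; NaOH, 30% H2O2
Reagents that add atoms: (−)-B-methoxydiisopinocampheylborane, COB([C@@H]1C[C@@H]2C[C@H]([C@H]1C)C2(C)C)[C@@H]1C[C@@H]2C[C@H]([C@H]1C)C2(C)C (its atoms stay only in 27)
Why: Brown alkoxyallylboration through a chair transition state: the (Z)-borane geometry gives the 7,8-syn relation, and the isopinocampheyl groups derived from (+)-α-pinene choose the aldehyde face that leads to (7R,8R), so C7 is set by reagent control and C5–C7 arrive with the terminal alkene.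

Step 18
Reactants: 28 C8 alcohol
Product: 29 C8 OTBS ether
Conditions: TBSOTf, 2,6-lutidine, CH2Cl2, −78 → −20 °C
Reagents that add atoms: tert-butyldimethylsilyl triflate, CC(C)(C)[Si](C)(C)OS(=O)(=O)C(F)(F)F
Why: Silylation with the triflate caps the hindered carbinol, so that C8 stays sp3 and inert to boranes until ring A is closed, avoiding an α-oxygenated β,γ-unsaturated ketone with a labile C7–H.

Step 19
Reactants: 29 fully protected chain
Product: 30 C14,C16-diol
Conditions: (NH4)2Ce(NO3)6 (5 equiv), MeCN/H2O (4:1), 0 °C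
Reagents that add atoms: none
Why: Tetravalent cerium oxidises both electron-rich arenes by single-electron transfer and water then releases C14–OH and C16–OH in one operation, while MOM, secondary TBS, iodoalkene and alkenes should survive the short exposure at 0 °C.

Step 20
Reactants: 30 diol
Product: 32 seco (E)-vinyl iodide with terminal alkene and α-methylene-γ-lactone in place (1S,7R,8R,12S,13R,14R,3E), via lactol 31 (not isolated)
Conditions: TEMPO (20 mol %), PhI(OAc)2 (3 equiv), CH2Cl2, rt
Reagents that add atoms: none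
Why: Oxoammonium oxidative lactonisation: the primary allylic alcohol is oxidised first, C14–OH traps the enal as lactol 31, and a second oxidation closes ring B, whose cis fusion follows from the C1 and C14 centres already in place.

Step 21
Reactants: 32 seco vinyl iodide
Product: 34 14-membered (3E)-ene methylene lactone (7-OMOM, 8-OTBS, 13-OMOM), via alkyl-9-BBN 33 (not isolated)
Conditions: (9-BBN)2 (1.5 equiv B–H), THF, 0 °C → rt; syringe-pump addition to PdCl2(dppf)·CH2Cl2 (15 mol %), AsPh3 (30 mol %), Cs2CO3 (3 equiv), DMF/THF/H2O, 45 °C, final about 1 mM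
Reagents that add atoms: 9-borabicyclo[3.3.1]nonane, [H]B1C2CCCC1CCC2 (its atoms stay only in 33)
Why: 9-BBN adds anti-Markovnikov to C5=C6 to give the C5 primary alkylborane 33, which carbonate and water turn into a borate; zerovalent palladium formed from PdCl2(dppf) inserts into C4–I with retention, the C5 alkyl group passes from boron to palladium, and reductive elimination makes the C4–C5 bond. The closest known reaction type is the macrocyclic B-alkyl Suzuki–Miyaura coupling of ω-alkenyl vinyl iodides at high dilution. It closes ring A, the 14-membered carbocycle C1–C14, by an end-to-end intramolecular sp3–sp2 coupling in which the new bond and the C3=C4 alkene both lie in the ring, and slow addition to a dilute catalyst solution favours closure over oligomerisation. No stereocentre is created, and the (3E) geometry is inherited from 32 because oxidative addition and reductive elimination both retain configuration at C4. The step needs chemoselective hydroboration: C5=C6 is the only monosubstituted electron-neutral alkene, C15=C17 is deactivated by the lactone carbonyl, C3=C4 is trisubstituted and iodine-bearing, and C8 is still sp3 so no 1,1-disubstituted alkene competes. A Heck reaction with C15=C17 is shut out because palladium on C4 stands trans to the C2 chain, dppf curbs β-hydride loss, and the C7 oxygen is γ to boron and palladium and cannot be eliminated.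

Step 22
Reactants: 34 macrocycle
Product: 35 macrocyclic C8 alcohol
Conditions: HF·pyridine, pyridine/THF, 0 °C → rt
Reagents that add atoms: none
Why: Fluoride-induced desilylation removes the only silyl ether, and the buffered, non-basic reagent should spare the methylene lactone and both MOM ethers.

Step 23
Reactants: 35 C8 alcohol
Product: 36 macrocyclic C8 ketone (7R)
Conditions: Dess–Martin periodinane, CH2Cl2, 0 °C → rt
Reagents that add atoms: none
Why: Dess–Martin oxidation of the single free alcohol; C6 is now saturated, so the α-alkoxy ketone no longer carries a doubly activated C7–H.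

Step 24
Reactants: 36 C8 ketone
Product: 37 bis-MOM triene (C8=C19 installed)
Conditions: Zn, CH2Br2, TiCl4 (pre-aged in THF), CH2Cl2, 0 °C → rt
Reagents that add atoms: dibromomethane, BrCBr
Why: Lombardo methylenation: the zinc/titanium gem-dimetallic reagent is non-basic, so C7 should not epimerise, and it methylenates ketones while leaving lactones and enoates alone.

Step 25
Reactants: 37 bis-MOM triene
Product: 38 7,13-diol triene
Conditions: Me2BBr (5 equiv), CH2Cl2, −78 °C; THF/sat. aq. NaHCO3
Reagents that add atoms: none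
Why: Bromoborane cleavage of acetal-type ethers goes at −78 °C through bromomethyl ethers that hydrolyse on bicarbonate work-up, conditions under which the lactone and the three alkenes should not react.

Step 26
Reactants: 38 diol triene
Product: 39 (3R,4R)-epoxide of 38
Conditions: D-fructose-derived Shi ketone (30 mol %), 2KHSO5·KHSO4·K2SO4, K2CO3, Bu4NHSO4 (cat.), MeCN/CH2(OMe)2, aq. Na2B4O7 buffer, 0 °C
Reagents that add atoms: potassium peroxymonosulfate, [K+].[O-]S(=O)(=O)OO
Why: Shi epoxidation: the chiral dioxirane reacts through a spiro transition state, for which the D-series ketone is known to give (R,R)-epoxides from (E)-trisubstituted alkenes, and the electron-rich C3=C4 should react well ahead of the 1,1-disubstituted C8=C19 and the electron-poor C15=C17.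

Step 27
Reactants: 39 epoxy diol
Product: 40 uprolide D
Conditions: camphorsulfonic acid (10 mol %), CH2Cl2, 0 °C → rt
Reagents that add atoms: none
Why: Acid-catalysed transannular 5-exo-tet epoxide opening closes ring C: C7–OH attacks the tertiary C4 from behind the C4–O bond (inversion, 4R to 4S) while C3 keeps its oxygen (3R), and both the more substituted carbon and the smaller ring favour this path over attack at C3 or by C13–OH.

## Compound list

1 | (S)-(+)-carvone | CC1=CC[C@@H](CC1=O)C(C)=C | starting material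
2 | (S)-10-chlorocarvone | CC1=CC[C@@H](CC1=O)C(=C)CCl | intermediate
3 | (S)-10-(4-methoxyphenoxy)carvone | CC1=CC[C@@H](CC1=O)C(=C)COc1ccc(OC)cc1 | intermediate
4 | (1S,4S,6S)-epoxy ketone | O=C1C[C@@H](C(=C)COc3ccc(OC)cc3)C[C@@H]2O[C@]12C | intermediate
5 | tosylhydrazone of 4 | Cc1ccc(cc1)S(=O)(=O)NN=C1C[C@@H](C(=C)COc3ccc(OC)cc3)C[C@@H]2O[C@]12C | intermediate
6 | (3R)-3-[3-(4-methoxyphenoxy)prop-1-en-2-yl]hept-5-ynal | CC#CC[C@H](CC=O)C(=C)COc1ccc(OC)cc1 | intermediate
7 | (14R)-α-(anilinooxy) aldehyde | CC#CC[C@H]([C@@H](ONc1ccccc1)C=O)C(=C)COc1ccc(OC)cc1 | intermediate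
8 | (14R)-2-(anilinooxy) alcohol | CC#CC[C@H]([C@@H](ONc1ccccc1)CO)C(=C)COc1ccc(OC)cc1 | intermediate
9 | (2R,3S)-hept-5-yne-1,2-diol | CC#CC[C@H]([C@@H](O)CO)C(=C)COc1ccc(OC)cc1 | intermediate
10 | 4-methoxybenzylidene acetal of 9 | CC#CC[C@H]([C@@H]1COC(O1)c1ccc(OC)cc1)C(=C)COc1ccc(OC)cc1 | intermediate
11 | C4 alkenylzirconocene chloride | C/C(=C\C[C@H]([C@@H]1COC(O1)c1ccc(OC)cc1)C(=C)COc1ccc(OC)cc1)[Zr](Cl)(C1C=CC=C1)C1C=CC=C1 | intermediate
12 | (3E)-4-iodoalkene acetal | C/C(I)=C\C[C@H]([C@@H]1COC(O1)c1ccc(OC)cc1)C(=C)COc1ccc(OC)cc1 | intermediate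
13 | C14 OPMB, C13 primary alcohol | C/C(I)=C\C[C@H]([C@@H](OCc1ccc(OC)cc1)CO)C(=C)COc1ccc(OC)cc1 | intermediate
14 | C13 aldehyde, C14 OPMB | C/C(I)=C\C[C@H]([C@@H](OCc1ccc(OC)cc1)C=O)C(=C)COc1ccc(OC)cc1 | intermediate
15 | tributyl[(E)-but-2-enyl]stannane | C/C=C/C[Sn](CCCC)(CCCC)CCCC | starting material
16 | syn,syn homoallylic alcohol (1S,12S,13R,14R) | C=C[C@H](C)[C@@H](O)[C@H](OCc1ccc(OC)cc1)[C@@H](C/C=C(\C)I)C(=C)COc1ccc(OC)cc1 | intermediate
17 | C13 MOM ether | C=C[C@H](C)[C@@H](OCOC)[C@H](OCc1ccc(OC)cc1)[C@@H](C/C=C(\C)I)C(=C)COc1ccc(OC)cc1 | intermediate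
18 | C10 alkyldicyclohexylborane | C1CCCCC1B(C1CCCCC1)CC[C@H](C)[C@@H](OCOC)[C@H](OCc1ccc(OC)cc1)[C@@H](C/C=C(\C)I)C(=C)COc1ccc(OC)cc1 | intermediate
19 | C10 primary alcohol | OCC[C@H](C)[C@@H](OCOC)[C@H](OCc1ccc(OC)cc1)[C@@H](C/C=C(\C)I)C(=C)COc1ccc(OC)cc1 | intermediate
20 | C10 primary iodide | ICC[C@H](C)[C@@H](OCOC)[C@H](OCc1ccc(OC)cc1)[C@@H](C/C=C(\C)I)C(=C)COc1ccc(OC)cc1 | intermediate
21 | acetonitrile | CC#N | starting material
22 | lithioacetonitrile | [Li]CC#N | intermediate
23 | C8 nitrile | N#CCCC[C@H](C)[C@@H](OCOC)[C@H](OCc1ccc(OC)cc1)[C@@H](C/C=C(\C)I)C(=C)COc1ccc(OC)cc1 | intermediate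
24 | C8 aldehyde | O=CCCC[C@H](C)[C@@H](OCOC)[C@H](OCc1ccc(OC)cc1)[C@@H](C/C=C(\C)I)C(=C)COc1ccc(OC)cc1 | intermediate
25 | allyl alcohol | C=CCO | starting material
26 | allyl methoxymethyl ether | C=CCOCOC | intermediate
27 | [(Z)-3-(methoxymethoxy)allyl]diisopinocampheylborane | COCO/C=C\CB([C@@H]1C[C@@H]2C[C@H]([C@H]1C)C2(C)C)[C@@H]1C[C@@H]2C[C@H]([C@H]1C)C2(C)C | intermediate
28 | (7R,8R)-7-OMOM-8-ol | C=C[C@@H](OCOC)[C@H](O)CCC[C@H](C)[C@@H](OCOC)[C@H](OCc1ccc(OC)cc1)[C@@H](C/C=C(\C)I)C(=C)COc1ccc(OC)cc1 | intermediate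
29 | C8 OTBS ether | C=C[C@@H](OCOC)[C@H](O[Si](C)(C)C(C)(C)C)CCC[C@H](C)[C@@H](OCOC)[C@H](OCc1ccc(OC)cc1)[C@@H](C/C=C(\C)I)C(=C)COc1ccc(OC)cc1 | intermediate
30 | C14,C16-diol | C=C[C@@H](OCOC)[C@H](O[Si](C)(C)C(C)(C)C)CCC[C@H](C)[C@@H](OCOC)[C@H](O)[C@@H](C/C=C(\C)I)C(=C)CO | intermediate
31 | α-methylene lactol | C=C[C@@H](OCOC)[C@H](O[Si](C)(C)C(C)(C)C)CCC[C@H](C)[C@@H](OCOC)[C@@H]1OC(O)C(=C)[C@@H]1C/C=C(\C)I | intermediate
32 | seco (E)-vinyl iodide, terminal alkene, lactone in place | C=C[C@@H](OCOC)[C@H](O[Si](C)(C)C(C)(C)C)CCC[C@H](C)[C@@H](OCOC)[C@@H]1OC(=O)C(=C)[C@@H]1C/C=C(\C)I | intermediate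
33 | C5 alkyl-9-BBN | C12CCCC(CCC1)B2CC[C@@H](OCOC)[C@H](O[Si](C)(C)C(C)(C)C)CCC[C@H](C)[C@@H](OCOC)[C@@H]1OC(=O)C(=C)[C@@H]1C/C=C(\C)I | intermediate
34 | 14-membered (3E)-ene methylene lactone | C1C[C@@H](OCOC)[C@H](O[Si](C)(C)C(C)(C)C)CCC[C@H](C)[C@@H](OCOC)[C@@H]2OC(=O)C(=C)[C@@H]2C/C=C1\C | intermediate
35 | macrocyclic C8 alcohol | C1C[C@@H](OCOC)[C@H](O)CCC[C@H](C)[C@@H](OCOC)[C@@H]2OC(=O)C(=C)[C@@H]2C/C=C1\C | intermediate
36 | macrocyclic C8 ketone | C1C[C@@H](OCOC)C(=O)CCC[C@H](C)[C@@H](OCOC)[C@@H]2OC(=O)C(=C)[C@@H]2C/C=C1\C | intermediate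
37 | bis-MOM triene | C1C[C@@H](OCOC)C(=C)CCC[C@H](C)[C@@H](OCOC)[C@@H]2OC(=O)C(=C)[C@@H]2C/C=C1\C | intermediate
38 | 7,13-diol triene | C1C[C@@H](O)C(=C)CCC[C@H](C)[C@@H](O)[C@@H]2OC(=O)C(=C)[C@@H]2C/C=C1\C | intermediate
39 | (3R,4R)-epoxy diol | C1C[C@@H](O)C(=C)CCC[C@H](C)[C@@H](O)[C@@H]2OC(=O)C(=C)[C@@H]2C[C@H]3O[C@]13C | intermediate
40 | uprolide D | C=C1CCC[C@H](C)[C@@H](O)[C@@H]2OC(=O)C(=C)[C@@H]2C[C@@H](O)[C@]2(C)CC[C@H]1O2 | target

## Step count and risks

Total step count: 27.
Longest linear sequence: 26 steps from (S)-carvone (steps 1–15 and 17–27).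

**Step 21.**
- What may go wrong: ring closure may lose out to intermolecular coupling. The alkylborane may be protodeboronated, or the alkylpalladium may lose β-hydride. Aqueous carbonate or surplus borane may add to the exocyclic methylene lactone.
- Fallback: this sets out from 32 and comes back at 34, replacing the borate by an alkylzinc so that the ring is closed without water or base.
- 9-BBN followed by NaBO3·4H2O should give the C5 primary alcohol F1, and I2/PPh3/imidazole the C5 primary iodide F2.
- Zn dust (activated with BrCH2CH2Br and Me3SiCl, THF, 35 °C, no LiCl) inserts only into the sp3 C–I bond to give the alkylzinc iodide F3.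
- This solution is run slowly into PdCl2(dppf) in THF/NMP. The intramolecular Negishi coupling makes the same C4–C5 bond with retention at C4.

**Step 26.**
- What may go wrong: the conformation of the 14-membered ring may expose one alkene face so strongly that it overrides the ketone catalyst, giving poor facial selectivity. Slow turnover may also let the C8=C19 allylic alcohol be oxidised.
- Fallback: this sets out from 36 and comes back at 40, moving ring C formation in front of the methylenation and switching from outside delivery to hydroxyl-directed delivery.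
- Me2BBr (as in step 25) should give the 7,13-dihydroxy ketone F4.
- With no C8=C19 alkene present, VO(acac)2/t-BuOOH bound to the bishomoallylic C7 alkoxide delivers oxygen to C3=C4 through a tether, to give the epoxy ketone F5.
- Camphorsulfonic acid closes ring C to the tetrahydrofuran ketone F6.
- An excess of the Zn/CH2Br2/TiCl4 reagent, which tolerates free hydroxyl groups, then installs C19.

**Step 24.**
- What may go wrong: methylenation may be slow at a ketone flanked by the C7 OMOM group. The titanium Lewis acid may strip a MOM ether or promote enolisation toward C7.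
- Fallback: this sets out from 36 and comes back at 37, building the alkene in two stages by a Peterson olefination.
- Me3SiCH2MgCl/CeCl3 (THF, −78 °C) is a non-basic 1,2-selective nucleophile that prefers the ketone to the lactone, and should give the β-hydroxysilane F7.
- HF·pyridine then triggers the elimination to C8=C19.

Further compounds
F1 | step 21 | C5 primary alcohol of 32 | OCC[C@@H](OCOC)[C@H](O[Si](C)(C)C(C)(C)C)CCC[C@H](C)[C@@H](OCOC)[C@@H]1OC(=O)C(=C)[C@@H]1C/C=C(\C)I
F2 | step 21 | C5 primary iodide | ICC[C@@H](OCOC)[C@H](O[Si](C)(C)C(C)(C)C)CCC[C@H](C)[C@@H](OCOC)[C@@H]1OC(=O)C(=C)[C@@H]1C/C=C(\C)I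
F3 | step 21 | C5 alkylzinc iodide | I[Zn]CC[C@@H](OCOC)[C@H](O[Si](C)(C)C(C)(C)C)CCC[C@H](C)[C@@H](OCOC)[C@@H]1OC(=O)C(=C)[C@@H]1C/C=C(\C)I
F4 | step 26 | 7,13-dihydroxy C8 ketone | C1C[C@@H](O)C(=O)CCC[C@H](C)[C@@H](O)[C@@H]2OC(=O)C(=C)[C@@H]2C/C=C1\C
F5 | step 26 | (3R,4R)-epoxy C8 ketone | C1C[C@@H](O)C(=O)CCC[C@H](C)[C@@H](O)[C@@H]2OC(=O)C(=C)[C@@H]2C[C@H]3O[C@]13C
F6 | step 26 | tetrahydrofuran C8 ketone | O=C1CCC[C@H](C)[C@@H](O)[C@@H]2OC(=O)C(=C)[C@@H]2C[C@@H](O)[C@]2(C)CC[C@H]1O2
F7 | step 24 | C8 β-hydroxysilane (C8 epimers) | C1C[C@@H](OCOC)C(O)(C[Si](C)(C)C)CCC[C@H](C)[C@@H](OCOC)[C@@H]2OC(=O)C(=C)[C@@H]2C/C=C1\C
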